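**Plan**

- Retrosynthesis: the two O-benzyl bonds at O5 and O7 are cut first. Then one disconnection removes the C3–C1' bond between ring C and ring B together with the O1–C2 bond of the pyranone, giving a ring A o-hydroxyaryl enaminone and 1,2,3,5-tetramethoxybenzene.
- Enabling feature: C3 of ring C lies between the C4 carbonyl and the heteroatom-bearing C2, so in an enaminone precursor it is the nucleophilic enamine carbon. C1' of ring B is ortho, ortho and para to the 2'-, 6'- and 4'-methoxy groups, and the parent arene has only two C–H positions (C4 and C6), equivalent by symmetry, so a dehydrogenative C–H/C–H union can give only the 2,3,4,6-tetramethoxyphenyl group.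
- Forward: rings A and B come preformed (2',4',6'-trihydroxyacetophenone and 3,4,5-trimethoxyphenol). Ring A is dibenzylated and converted to the enaminone, ring B is completed by one methylation, the anodic cross-coupling joins them at C3–C1', and ring C closes in the same flask through O1–C2 with loss of Me2NH. Hydrogenolysis then frees the 5- and 7-hydroxyls.
- Helpers: NMe2 is the temporary activating group (enamine donor, then leaving group); the benzyl ethers are the temporary protecting groups.
- Stereochemistry: the target has no stereocentre, so none has to be set.

Key step: step 4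

Remark: rotation about the C3–C1' bond is taken as free at room temperature (no axis is specified), so the target is treated as achiral.

**Route**

Step 1
Reactants: 1 3,4,5-trimethoxyphenol
Product: 2 1,2,3,5-tetramethoxybenzene
Conditions: MeI, K2CO3, acetone, reflux
Reagents that add atoms: iodomethane, CI
Why: Williamson ether synthesis on an unhindered phenoxide should give the symmetric arene whose only two C–H positions are equivalent.

Step 2
Reactants: 3 1-(2,4,6-trihydroxyphenyl)ethan-1-one (2',4',6'-trihydroxyacetophenone)
Product: 4 1-[2,4-bis(benzyloxy)-6-hydroxyphenyl]ethan-1-one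
Conditions: BnBr (2.05 equiv), K2CO3, DMF, rt
Reagents that add atoms: benzyl bromide, BrCc1ccccc1
Why: Williamson O-benzylation should take the para hydroxyl and one ortho hydroxyl and then stop, because the remaining hydroxyl is hydrogen-bonded to the ketone and is the least nucleophilic.

Step 3
Reactants: 4 1-[2,4-bis(benzyloxy)-6-hydroxyphenyl]ethan-1-one
Product: 5 (E)-1-[2,4-bis(benzyloxy)-6-hydroxyphenyl]-3-(dimethylamino)prop-2-en-1-one
Conditions: Me2NCH(OMe)2, toluene, 95 °C
Reagents that add atoms: N,N-dimethylformamide dimethyl acetal, COC(OC)N(C)C
Why: Condensation of the methyl ketone with the amide acetal (enaminone formation) is standard for o-hydroxyacetophenones and should give the thermodynamic E enaminone, whose geometry is lost later.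

Step 4
Reactants: 5 (E)-1-[2,4-bis(benzyloxy)-6-hydroxyphenyl]-3-(dimethylamino)prop-2-en-1-one, 2 1,2,3,5-tetramethoxybenzene
Product: 8 5,7-bis(benzyloxy)-3-(2,3,4,6-tetramethoxyphenyl)-4H-chromen-4-one, via alpha-aryl enaminone 6 (not isolated), via 2-(dimethylamino)isoflavanone 7 (not isolated)
Conditions: 2 (3 equiv), undivided cell, reticulated vitreous carbon anode, platinum cathode, constant current, 2.2 F/mol based on 5, Bu4NBF4 (0.1 M), 2,6-lutidine (2 equiv), (CF3)2CHOH/CH2Cl2 4:1, rt; then AcOH, 50 °C
Reagents that add atoms: none
Why: Proposed new method: anodic oxidation should turn 2, the most electron-rich component, into its radical cation (long-lived in the fluorinated alcohol), which is attacked at C4 (equivalent to C6) by the enamine alpha-carbon of 5, and a second electron transfer with loss of the ring proton rearomatises ring B to give the iminium form of 6 while protons are reduced to H2 at the cathode; should 5 be oxidised first, attack of 2 on its radical cation gives the same bond. The closest known reaction types are the capture of alkoxyarene radical cations by beta-dicarbonyl carbon nucleophiles in fluorinated alcohols, anodic dehydrogenative arene-arene cross-coupling, and the oxidative alpha-functionalisation/annulation of o-hydroxyaryl enaminones to 3-halo-, 3-sulfenyl- and 3-selanylchromones. Ring C closes by 6-exo-trig attack of the phenol oxygen on the iminium carbon (a 6-endo-trig oxa-Michael addition if counted from neutral 6) to give 7, and loss of Me2NH then aromatises the pyranone. No stereocentre is set, since the two centres of 7 are erased by the elimination. The step needs one arylation site on each partner and cross-coupling over homo-coupling: the symmetry of 2 leaves a single possible site, the NMe2 donor makes the future C3 far more nucleophilic than C6 and C8 of the acyl-deactivated ring A or than a second molecule of 2, and the product should resist further oxidation because its ring B is twisted out of conjugation and bears the electron-poor chromone. The benzyl ethers and the lutidine buffer are there to prevent oxidation of ring A phenols and premature acid-driven closure of 5 to the 3-unsubstituted chromone.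

Step 5
Reactants: 8 5,7-bis(benzyloxy)-3-(2,3,4,6-tetramethoxyphenyl)-4H-chromen-4-one
Product: 9 5,7-dihydroxy-3-(2,3,4,6-tetramethoxyphenyl)-4H-chromen-4-one
Conditions: H2 (1 atm), 10% Pd/C, EtOAc/MeOH, rt
Reagents that add atoms: none
Why: Catalytic hydrogenolysis of aryl benzyl ethers should release both phenols while the methyl ethers and the hindered C2–C3 double bond of the vinylogous ester remain, provided the reaction is stopped at full debenzylation.

**Compound list**

1 | 3,4,5-trimethoxyphenol | COc1cc(O)cc(OC)c1OC | starting material
2 | 1,2,3,5-tetramethoxybenzene | COc1cc(OC)cc(OC)c1OC | intermediate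
3 | 1-(2,4,6-trihydroxyphenyl)ethan-1-one | CC(=O)c1c(O)cc(O)cc1O | starting material
4 | 1-[2,4-bis(benzyloxy)-6-hydroxyphenyl]ethan-1-one | CC(=O)c1c(O)cc(OCc2ccccc2)cc1OCc1ccccc1 | intermediate
5 | (E)-1-[2,4-bis(benzyloxy)-6-hydroxyphenyl]-3-(dimethylamino)prop-2-en-1-one | CN(C)/C=C/C(=O)c1c(O)cc(OCc2ccccc2)cc1OCc1ccccc1 | intermediate
6 | 1-[2,4-bis(benzyloxy)-6-hydroxyphenyl]-3-(dimethylamino)-2-(2,3,4,6-tetramethoxyphenyl)prop-2-en-1-one (alpha-aryl enaminone, first formed as its C-protonated iminium form; double-bond geometry not defined; not isolated) | CN(C)C=C(C(=O)c1c(O)cc(OCc2ccccc2)cc1OCc1ccccc1)c1c(OC)cc(OC)c(OC)c1OC | intermediate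
7 | 5,7-bis(benzyloxy)-2-(dimethylamino)-3-(2,3,4,6-tetramethoxyphenyl)chroman-4-one (mixture of diastereomers; not isolated) | CN(C)C1Oc2cc(OCc3ccccc3)cc(OCc3ccccc3)c2C(=O)C1c1c(OC)cc(OC)c(OC)c1OC | intermediate
8 | 5,7-bis(benzyloxy)-3-(2,3,4,6-tetramethoxyphenyl)-4H-chromen-4-one | COc1cc(OC)c(-c2coc3cc(OCc4ccccc4)cc(OCc4ccccc4)c3c2=O)c(OC)c1OC | intermediate
9 | 5,7-dihydroxy-3-(2,3,4,6-tetramethoxyphenyl)-4H-chromen-4-one | COc1cc(OC)c(-c2coc3cc(O)cc(O)c3c2=O)c(OC)c1OC | target

**Step count**

Total step count: 5.
Longest linear sequence: 4 steps (3 to 4 to 5 to 8 to 9, steps 2, 3, 4 and 5); step 1 is a one-step side branch that joins at step 4.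

**Steps most likely to fail**

1. Step 4 (Proposed new method). What may go wrong:
   - homo-coupling of the radical cation of 2;
   - non-oxidative ring closure of 5 to the 3-unsubstituted chromone before the C–C bond forms;
   - over-oxidation of the product as charge is passed.

   The fallback uses known chemistry, sets out from 5 and 2, and comes back at 8. Compound 5 is treated with I2 (pyridine, CHCl3, rt; iodocyclisation with loss of Me2NH) to give 5,7-bis(benzyloxy)-3-iodo-4H-chromen-4-one F1. Compound 2 is lithiated between its 3- and 5-methoxy groups (n-BuLi, THF, 0 °C), quenched with B(OMe)3 and hydrolysed to (2,3,4,6-tetramethoxyphenyl)boronic acid F2. Suzuki–Miyaura coupling of F1 with F2 (Pd(OAc)2, SPhos, K3PO4, toluene/H2O, 90 °C) should give 8, which re-enters at step 5.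

2. Step 5. What may go wrong: hydrogenation of the C2–C3 double bond of ring C alongside the hydrogenolysis, or stalling at the mono-benzyl stage. The fallback goes from 8 directly to 9 by Lewis-acid debenzylation with BCl3 and pentamethylbenzene as benzyl-cation scavenger (CH2Cl2, −78 °C). It uses no hydrogen and should leave aryl methyl ethers intact at this temperature. It makes no new compound (F0).

3. Step 2. What may go wrong: over-alkylation to the tri-ether or incomplete conversion, giving mixtures of mono-, di- and tribenzyl ethers. The fallback sets out from 3 and comes back at 4. Exhaustive benzylation (excess BnBr, K2CO3, DMF, 60 °C) gives 1-[2,4,6-tris(benzyloxy)phenyl]ethan-1-one F3. Chelation-controlled removal of one ortho benzyl group with MgBr2·OEt2 (toluene/Et2O, reflux) then returns 4.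

**Further compounds**

F1 | step 4 | 5,7-bis(benzyloxy)-3-iodo-4H-chromen-4-one | O=c1c(I)coc2cc(OCc3ccccc3)cc(OCc3ccccc3)c12
F2 | step 4 | (2,3,4,6-tetramethoxyphenyl)boronic acid | COc1cc(OC)c(B(O)O)c(OC)c1OC
F0 | step 5 | none | none
F3 | step 2 | 1-[2,4,6-tris(benzyloxy)phenyl]ethan-1-one | CC(=O)c1c(OCc2ccccc2)cc(OCc2ccccc2)cc1OCc1ccccc1
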